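The synthesis rests on opening ring C at O4–C3. C3 carries both a methyl group and O4. This is the Markovnikov adduct pattern of the ring A phenol O4–H (on C4a, flanked by C5–OMe and C8a–O1) across a vinyl group on C2. One cobalt-hydride hydrogen-atom-transfer/radical-polar crossover cyclisation therefore makes the C3 methyl, the O4–C3 bond, ring C and the C3 stereocentre, relayed from C2. The precursor is the (S)-1-arylallyl ether of a 5-bromo-3-methoxycatechol with O4–H free. Bromine holds C7 for the propenyl group, and the ring B phenol is masked as an electron-withdrawing, base-labile tert-butyl carbonate.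

Key step: step 6

Remarks on the chemistry
- **Numbering:** the 1,4-benzodioxine numbering of the target (O1, C2, C3, O4, C4a, C5–C8, C8a) is used for all intermediates. Ring A is the benzo ring, ring B the syringyl ring and ring C the dioxane ring.
- **Stereochemical check:** the target is trans-(2R,3R). In the open compounds 7–9 the same spatial arrangement at C2 is labelled (S), because vinyl ranks below aryl whereas C3 of ring C ranks above it. Nothing is inverted in step 6.
- **Mask on ring B:** an acetal-type mask was rejected. Its acidic removal would meet an acid-sensitive propenylarene and a para-hydroxybenzylic C2–O1 bond. It would also leave ring B electron-rich enough to favour C2–O1 ionisation and aryl migration in the key step. The aryl tert-butyl carbonate avoids both problems and is installed together with the allylic leaving group.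
- **Aldehyde-to-phenol exchange:** a peracid is used instead of alkaline peroxide. Aldehyde 7 has no free ortho or para hydroxyl group, and alkaline peroxide would strip the carbonate.
- **Assumption:** the (Sa,Sc,Sc) antipode of ligand L is taken to give the (S)-ether. Both antipodes are commercial, so the sense of induction is checked on the first batch and the mirror-image ligand is used if needed. L = N,N-bis(1-phenylethyl)dinaphtho[2,1-d:1',2'-f][1,3,2]dioxaphosphepin-4-amine.

Step 1
Reactants: 1 syringaldehyde; 2 monoethyl malonate
Product: 3 ethyl (E)-3-(4-hydroxy-3,5-dimethoxyphenyl)prop-2-enoate (ethyl sinapate)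
Conditions: 2 (1.5 equiv), piperidine (0.1 equiv), pyridine, 80 °C
Reagents that add atoms: none
Why: The Knoevenagel–Doebner condensation with a malonic half-ester tolerates the free phenol, and the decarboxylative elimination gives the (E)-cinnamate directly.

Step 2
Reactants: 3 ethyl sinapate
Product: 4 sinapyl alcohol, (E)-4-(3-hydroxyprop-1-enyl)-2,6-dimethoxyphenol
Conditions: DIBAL-H (4 equiv), toluene, 0 °C; EtOH quench, aq. potassium sodium tartrate
Reagents that add atoms: none
Why: Excess DIBAL-H first caps the phenol as its aluminium phenoxide and then carries out the standard 1,2-reduction of a conjugated ester to the allylic alcohol without touching the alkene.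

Step 3
Reactants: 4 sinapyl alcohol
Product: 5 (E)-3-[4-(tert-butoxycarbonyloxy)-3,5-dimethoxyphenyl]prop-2-enyl tert-butyl carbonate
Conditions: Boc2O (2.4 equiv), DMAP (0.1 equiv), CH2Cl2, 0 °C to rt
Reagents that add atoms: di-tert-butyl dicarbonate, CC(C)(C)OC(=O)OC(=O)OC(C)(C)C
Why: DMAP-catalysed O-acylation converts the phenol and the primary allylic alcohol alike, so one operation installs the leaving group for step 4 and the base-labile, electron-withdrawing mask of ring B.

Step 4
Reactants: 5 bis-carbonate; 6 4-bromo-2-hydroxy-6-methoxybenzaldehyde
Product: 7 (S)-4-bromo-2-({1-[4-(tert-butoxycarbonyloxy)-3,5-dimethoxyphenyl]prop-2-enyl}oxy)-6-methoxybenzaldehyde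
Conditions: [Ir(cod)Cl]2 (2 mol %), (Sa,Sc,Sc)-L (4 mol %), pre-activated with n-PrNH2 (THF, 50 °C, volatiles then removed); 6 (1.3 equiv), K3PO4 (1 equiv), THF, rt
Reagents that add atoms: none
Why: In this iridium-catalysed asymmetric allylic etherification the cyclometallated phosphoramidite complex ionises only the allylic carbonate, the aryloxide attacks the aryl-bearing allyl terminus anti to the metal with the ligand fixing the face and hence (S)-C2, and the ortho-formyl group marks the future O4 site so that only O1 can be alkylated.

Step 5
Reactants: 7 aldehyde ether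
Product: 9 tert-butyl 4-[(1S)-1-(5-bromo-2-hydroxy-3-methoxyphenoxy)prop-2-enyl]-2,6-dimethoxyphenyl carbonate, via aryl formate 8 (not isolated)
Conditions: mCPBA (1.3 equiv), CH2Cl2, 0 °C to rt; aq. Na2S2O3/NaHCO3 wash; crude 8, Et3N (0.5 equiv), MeOH, 0 °C
Reagents that add atoms: meta-chloroperoxybenzoic acid, O=C(OO)c1cccc(Cl)c1
Why: In this Dakin-type Baeyer–Villiger oxidation the ring A aryl group flanked by two oxygen donors migrates far faster than the peracid can epoxidise the electron-poor monosubstituted alkene, and the very labile formate is then transesterified under conditions that leave the hindered aryl carbonate and C2 untouched.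

Step 6
Reactants: 9 phenol allyl ether
Product: 10 tert-butyl 4-[(2R,3R)-7-bromo-5-methoxy-3-methyl-2,3-dihydro-1,4-benzodioxin-2-yl]-2,6-dimethoxyphenyl carbonate
Conditions: [N,N'-bis(3,5-di-tert-butylsalicylidene)-2,3-dimethylbutane-2,3-diaminato]cobalt (10 mol %), N-fluoro-2,4,6-trimethylpyridinium triflate (1.5 equiv), (Me2SiH)2O (1.5 equiv), degassed PhCF3, 0 °C to rt, Ar
Reagents that add atoms: none
Why: The divalent cobalt complex is oxidised by the N-fluoropyridinium salt and turned by the silane into a cobalt hydride, which passes a hydrogen atom to the unhindered terminal CH2 and so makes the C3 methyl, after which the secondary C3 radical is captured by cobalt and the alkylcobalt is oxidised to a tetravalent, cation-like species. O4 then displaces cobalt from C3 while the liberated collidine takes the phenolic proton, which is the known cobalt-hydride radical-polar crossover hydroalkoxylation of monosubstituted alkenes by tethered O–H groups. Ring C (O4, C4a, C8a, O1, C2, C3) closes in the 6-exo mode (exo-tet at the alkylcobalt stage), and the 7-endo alternative is excluded because hydrogen goes to the alkene terminus. C3 is controlled by C2: Co–C homolysis lets the two C3-epimeric alkylcobalts interconvert, and the one that closes through a half-chair with the C2 aryl and C3 methyl groups both pseudo-equatorial reacts faster (Curtin–Hammett), which should favour the trans-(2R,3R) isomer. Chemoselectivity is secured because the vinyl group is the only alkene present, with bromine standing in for the styrenic propenyl group and blocking the para position of the phenol against oxidation. The aryl carbonate lowers the donor power of ring B and so disfavours C2–O1 ionisation, aryl shift to C3 and arene oxidation, while the high cobalt loading and low temperature shorten the lifetime of the free C3 radical.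

Step 7
Reactants: 10 bromobenzodioxane; 11 (E)-prop-1-enylboronic acid
Product: 13 4-[(2R,3R)-5-methoxy-3-methyl-7-[(E)-prop-1-enyl]-2,3-dihydro-1,4-benzodioxin-2-yl]-2,6-dimethoxyphenol (target), via O-Boc propenyl compound 12 (not isolated)
Conditions: 11 (1.5 equiv), Pd(OAc)2 (2 mol %), SPhos (4 mol %), K3PO4 (3 equiv), THF/H2O 10:1, 40 °C; then MeOH, rt; aq. NH4Cl work-up
Reagents that add atoms: none
Why: The Suzuki–Miyaura coupling transfers the propenyl group with retention of E geometry at the only C–Br bond, and the phosphate base in methanol then cleaves the phenolic carbonate by transesterification, so no acid meets the propenylarene or the para-hydroxybenzylic C2–O1 bond and both stereocentres stay as set.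

Compound list
1 | syringaldehyde | O=Cc1cc(OC)c(O)c(OC)c1 | starting material
2 | monoethyl malonate | CCOC(=O)CC(=O)O | starting material
3 | ethyl (E)-sinapate | CCOC(=O)/C=C/c1cc(OC)c(O)c(OC)c1 | intermediate
4 | sinapyl alcohol | OC/C=C/c1cc(OC)c(O)c(OC)c1 | intermediate
5 | (E)-3-[4-(tert-butoxycarbonyloxy)-3,5-dimethoxyphenyl]prop-2-enyl tert-butyl carbonate | CC(C)(C)OC(=O)OC/C=C/c1cc(OC)c(OC(=O)OC(C)(C)C)c(OC)c1 | intermediate
6 | 4-bromo-2-hydroxy-6-methoxybenzaldehyde | COc1cc(Br)cc(O)c1C=O | starting material
7 | (S)-4-bromo-2-({1-[4-(tert-butoxycarbonyloxy)-3,5-dimethoxyphenyl]prop-2-enyl}oxy)-6-methoxybenzaldehyde | O=Cc1c(OC)cc(Br)cc1O[C@H](c1cc(OC)c(OC(=O)OC(C)(C)C)c(OC)c1)C=C | intermediate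
8 | (S)-4-bromo-2-({1-[4-(tert-butoxycarbonyloxy)-3,5-dimethoxyphenyl]prop-2-enyl}oxy)-6-methoxyphenyl formate | O=COc1c(OC)cc(Br)cc1O[C@H](c1cc(OC)c(OC(=O)OC(C)(C)C)c(OC)c1)C=C | intermediate
9 | tert-butyl 4-[(1S)-1-(5-bromo-2-hydroxy-3-methoxyphenoxy)prop-2-enyl]-2,6-dimethoxyphenyl carbonate | Oc1c(OC)cc(Br)cc1O[C@H](c1cc(OC)c(OC(=O)OC(C)(C)C)c(OC)c1)C=C | intermediate
10 | tert-butyl 4-[(2R,3R)-7-bromo-5-methoxy-3-methyl-2,3-dihydro-1,4-benzodioxin-2-yl]-2,6-dimethoxyphenyl carbonate | Brc1cc(OC)c2c(c1)O[C@H](c1cc(OC)c(OC(=O)OC(C)(C)C)c(OC)c1)[C@@H](C)O2 | intermediate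
11 | (E)-prop-1-enylboronic acid | C/C=C/B(O)O | starting material
12 | tert-butyl 4-[(2R,3R)-5-methoxy-3-methyl-7-[(E)-prop-1-enyl]-2,3-dihydro-1,4-benzodioxin-2-yl]-2,6-dimethoxyphenyl carbonate | C/C=C/c1cc(OC)c2c(c1)O[C@H](c1cc(OC)c(OC(=O)OC(C)(C)C)c(OC)c1)[C@@H](C)O2 | intermediate
13 | 4-[(2R,3R)-5-methoxy-3-methyl-7-[(E)-prop-1-enyl]-2,3-dihydro-1,4-benzodioxin-2-yl]-2,6-dimethoxyphenol | C/C=C/c1cc(OC)c2c(c1)O[C@H](c1cc(OC)c(O)c(OC)c1)[C@@H](C)O2 | target

Total step count: 7. Longest linear sequence: 7 steps (1 to 13).

Steps most likely to fail

**Step 6.**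
- *What may go wrong:* After hydrogen-atom transfer the C3 radical may expel the ring A aryloxyl by β-scission of C2–O1. It may also hand the C2 hydrogen back to cobalt, so that the alkene migrates into conjugation and C2 is erased.
- At the cation-like stage ring B or the C2 hydrogen may shift to C3, and facial selectivity at C3 may be modest.
- Any cis isomer has to be removed at the stage of 10, because a later epimerisation at C2 would turn it into the mirror-image trans series.
- *Fallback (polar alkene activation, with no radical or cation at C3):* it sets out from 9. Iodoetherification (I2, NaHCO3, MeCN, 0 °C) closes the same O4–C3 bond in the same 6-exo sense through an iodonium ion. This gives tert-butyl 4-[(2R,3S)-7-bromo-3-(iodomethyl)-5-methoxy-2,3-dihydro-1,4-benzodioxin-2-yl]-2,6-dimethoxyphenyl carbonate F1.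
- The primary C–I bond of F1 is then reduced with Bu3SnH (1.1 equiv, concentrated solution, Et3B/air, toluene, 0 °C). This reduction is much faster than attack on the aryl C–Br bond and faster than ring opening of the primary radical. The fallback comes back at 10.

**Step 4.**
- *What may go wrong:* The formyl-stabilised aryloxide is a weak and potentially chelating nucleophile, and it is also a good leaving group. Slow turnover, re-ionisation of the branched ether, drift to the linear isomer and erosion of enantiopurity are therefore the main concerns.

**Step 7.**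
- *What may go wrong:* The alkenylboronic acid may undergo protodeboronation or slow transmetalation, and E geometry may be partly lost.
- Once the phenoxide is unmasked in warm base, C2–O1 may open reversibly through a quinone methide, with loss of trans purity.
- *Fallback (neutral coupling, alkene geometry from thermodynamic isomerisation, deprotection as a separate operation):* it sets out from 10. Stille coupling with allyltributylstannane (Pd(PPh3)4, toluene, 90 °C) gives tert-butyl 4-[(2R,3R)-7-allyl-5-methoxy-3-methyl-2,3-dihydro-1,4-benzodioxin-2-yl]-2,6-dimethoxyphenyl carbonate F2.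
- RuHCl(CO)(PPh3)3 (cat., toluene, 80 °C) then moves the double bond into conjugation in favour of the E isomer. The fallback comes back at 12, which is now isolated and purified before a brief K2CO3/MeOH treatment at rt gives 13.

Further compounds
F1 | step 6 | tert-butyl 4-[(2R,3S)-7-bromo-3-(iodomethyl)-5-methoxy-2,3-dihydro-1,4-benzodioxin-2-yl]-2,6-dimethoxyphenyl carbonate | Brc1cc(OC)c2c(c1)O[C@H](c1cc(OC)c(OC(=O)OC(C)(C)C)c(OC)c1)[C@@H](CI)O2
F2 | step 7 | tert-butyl 4-[(2R,3R)-7-allyl-5-methoxy-3-methyl-2,3-dihydro-1,4-benzodioxin-2-yl]-2,6-dimethoxyphenyl carbonate | C=CCc1cc(OC)c2c(c1)O[C@H](c1cc(OC)c(OC(=O)OC(C)(C)C)c(OC)c1)[C@@H](C)O2
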